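# Total synthesis of guangsangon N by a cation–enol ring closure

## Retrosynthetic overview
1. The chalcone + dehydroprenylarene [4+2] is not used. The methylcyclohexene is treated like an α-terpinyl ring and closed at C3–C4 by a linalyl→terpinyl-type cation–enol cyclisation (an ionic "alicyclic Claisen") of an acyclic tertiary styryl carbinol that carries a δ-aryl ketone.
2. The carbinol comes from an alkenylcerium (C2–C3 plus the bromoresorcinol ring) adding to the methyl ketone of an (S)-1,5-diketone, forming the C1–C2 bond.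
3. The (S)-1,5-diketone comes from an organocatalytic decarboxylative Michael addition (C4–C5 bond). This one stereocentre (C5) relays to C3, and C4 is set thermodynamically.
4. The labile flavanone C2 is set last, by Rh-catalysed asymmetric 1,4-addition of the core arylboronate to a 7-silyloxychromone, followed by global desilylation.
5. Ring order: the arenes and the pyranone ring are purchased, the cyclohexene forms in step 9, and the chromone becomes a chromanone in step 12.

**Numbering used below:** C1 (Me) = C2H, C3 (Ar1), C4 (aroyl), C5 (Ar3), C6H2. The target is (3R,4R,5S), which is all-trans, with a (2S)-flavanone. TBS = tert-butyldimethylsilyl.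

**Assumption:** the sense of induction in steps 5 and 12 is assigned by analogy, as stated in those steps. The antipodal catalyst is used if the sense turns out to be reversed.

## Route

**Step 1**
- Reactants: 1, 2,4-dihydroxybenzaldehyde
- Product: 2, 2,4-bis(TBSO)benzaldehyde
- Conditions: TBSCl, imidazole, DMAP, DMF, rt
- Reagents that add atoms: TBSCl, CC(C)(C)[Si](C)(C)Cl
- Why: Standard phenol silylation; TBS withstands every later step and comes off under near-neutral fluoride at the end.

**Step 2**
- Reactants: 2; 3, 1-(triphenylphosphoranylidene)propan-2-one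
- Product: 4, (E)-4-[2,4-bis(TBSO)phenyl]but-3-en-2-one
- Conditions: toluene, 100 °C
- Reagents that add atoms: ylide 3, CC(=O)C=P(c1ccccc1)(c1ccccc1)c1ccccc1
- Why: Wittig olefination with a stabilised ylide is E-selective and base-free, so the aryl silyl ethers survive.

**Step 3**
- Reactants: 5, 2',4'-dihydroxyacetophenone
- Product: 6, 2',4'-bis(TBSO)acetophenone
- Conditions: TBSCl, imidazole, DMAP, DMF, 50 °C
- Reagents that add atoms: TBSCl, CC(C)(C)[Si](C)(C)Cl
- Why: Phenol silylation; gentle heating overcomes the hydrogen-bonded 2'-OH.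

**Step 4**
- Reactants: 6
- Product: 7, 3-[2,4-bis(TBSO)phenyl]-3-oxopropanoic acid
- Conditions: LiHMDS, THF, −78 °C; CO2; cold aq. KHSO4; used at once
- Reagents that add atoms: carbon dioxide, O=C=O
- Why: Carboxylation of the kinetic lithium enolate, with a short enolate lifetime at −78 °C to suppress O→O silyl migration.

**Step 5**
- Reactants: 4; 7 (1.5 equiv)
- Product: 8, (S)-1,3-bis[2,4-bis(TBSO)phenyl]hexane-1,5-dione
- Conditions: 1-[(1R,2R)-2-amino-1,2-diphenylethyl]-3-[3,5-bis(trifluoromethyl)phenyl]thiourea (10 mol %), toluene, rt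
- Reagents that add atoms: none (CO2 is lost)
- Why: Enantioselective decarboxylative Michael addition in which the primary amine forms the iminium of 4, the thiourea organises the β-keto acid, and loss of CO2 makes the addition irreversible; this sets C5 as S, the same spatial sense as (R,R)-DPEN giving (R)-warfarin.

**Step 6**
- Reactants: 9, 5-bromo-2,4-dihydroxybenzaldehyde
- Product: 10, 5-bromo-2,4-bis(TBSO)benzaldehyde
- Conditions: TBSCl, imidazole, DMAP, DMF, rt
- Reagents that add atoms: TBSCl, CC(C)(C)[Si](C)(C)Cl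
- Why: Phenol silylation; the bromide is the later handle for the flavanone.

**Step 7**
- Reactants: 10
- Product: 11, (E)-1-bromo-5-(2-iodovinyl)-2,4-bis(TBSO)benzene
- Conditions: CrCl2, CHI3, THF, 0 °C → rt
- Reagents that add atoms: iodoform, IC(I)I
- Why: Takai olefination is E-selective for aryl aldehydes and leaves ArBr and ArOTBS untouched.

**Step 8**
- Reactants: 11 (1.3 equiv); 8
- Product: 12, (3S,6E)-7-[5-bromo-2,4-bis(TBSO)phenyl]-1,3-bis[2,4-bis(TBSO)phenyl]-5-hydroxy-5-methylhept-6-en-1-one (about 1:1 at the carbinol carbon, which does not matter)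
- Conditions: 11, t-BuLi (2.0 equiv), Et2O, −78 °C; CeCl3, THF, −78 °C; then 8, −78 → −40 °C; neutral work-up, used crude
- Reagents that add atoms: none
- Why: Vinyl I/Li exchange outpaces ArBr exchange, and the weakly basic organocerium adds 1,2 to the methyl ketone in preference to the hindered, strongly donor-deactivated 2,4-disilyloxyaryl ketone.

**Step 9 (key step)**
- Reactants: 12
- Product: 13, [(1R,2R,6S)-2-[5-bromo-2,4-bis(TBSO)phenyl]-6-[2,4-bis(TBSO)phenyl]-4-methylcyclohex-3-en-1-yl][2,4-bis(TBSO)phenyl]methanone (all-trans)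
- Conditions: Bi(OTf)3 (5 mol %), 4 Å MS, CH2Cl2/MeNO2, 0.01 M, −40 → 0 °C; Et3N quench; then DBU (0.3 equiv), rt
- Reagents that add atoms: none (H2O is lost)
- Why: Proposed new method: ionisation of the tertiary, allylic and 2,4-dioxygenated-cinnamyl alcohol erases the carbinol stereocentre and gives an E-allyl cation that is captured reversibly by the ketone oxygen (giving a 2-styryl-3,4-dihydro-2H-pyran) and then irreversibly by the only available enol carbon (C4) at terminus C3 (attack at C1 would give a cyclobutane), through a chair-like transition state with the C5 aryl equatorial and the E-aryl pseudo-equatorial, which places Ar1 cis to Ar3 (3R from 5S), while C4 ends trans to both through equatorial attack plus enol/DBU equilibration to the all-equatorial isomer; the closest known reaction types are acid-catalysed dehydrative allylation of carbonyl enols with π-activated alcohols, the Claisen rearrangement of 2-vinyl-3,4-dihydro-2H-pyrans to 4-acylcyclohexenes, and the linalyl→α-terpinyl cation cyclisation.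

**Step 10**
- Reactants: 13
- Product: 14, the corresponding aryl pinacol boronate (Br replaced by Bpin; stereocentres unchanged)
- Conditions: B2pin2, Pd(dppf)Cl2 (5 mol %), KOAc, 1,4-dioxane, 85 °C
- Reagents that add atoms: bis(pinacolato)diboron, CC1(C)OB(OC1(C)C)B1OC(C)(C)C(C)(C)O1
- Why: Miyaura borylation; KOAc is too weak a base to affect the silyl ethers, and C4 already sits at its thermodynamic configuration.

**Step 11**
- Reactants: 15, 7-hydroxy-4H-chromen-4-one
- Product: 16, 7-(TBSO)-4H-chromen-4-one
- Conditions: TBSCl, imidazole, DMF, rt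
- Reagents that add atoms: TBSCl, CC(C)(C)[Si](C)(C)Cl
- Why: Phenol silylation.

**Step 12**
- Reactants: 14; 16 (3 equiv)
- Product: 17, hepta-O-TBS guangsangon N (new flavanone C2 = S)
- Conditions: [Rh(OH)(cod)]2 (2.5 mol %), (S)-MeO-F12-BIPHEP (5.5 mol %), toluene/H2O 10:1, 35 °C
- Reagents that add atoms: none (water supplies only H)
- Why: Hayashi–Miyaura Rh-catalysed asymmetric conjugate arylation of a chromone; C2 is set by the catalyst alone (S-biaryl bisphosphine gives 2S, the same facial sense as (S)-BINAP giving (S)-3-arylcyclohexanone), the neutral low-temperature medium avoids retro-oxa-Michael, and the minor core enantiomer becomes a separable diastereomer.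

**Step 13**
- Reactants: 17
- Product: 18, guangsangon N
- Conditions: Et3N·3HF (excess), THF, 0 °C → rt
- Reagents that add atoms: none
- Why: Fluoride desilylation of the seven aryl silyl ethers in a slightly acidic medium, so no phenoxide or quinone-methide racemisation occurs at flavanone C2, no epimerisation occurs at C4, and no acid-induced cyclisation onto the alkene occurs.

## Compound list

| No. | Name | SMILES | Role |
|---|---|---|---|
| 1 | 2,4-dihydroxybenzaldehyde | O=Cc1ccc(O)cc1O | starting material |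
| 2 | 2,4-bis(TBSO)benzaldehyde | O=Cc1ccc(O[Si](C)(C)C(C)(C)C)cc1O[Si](C)(C)C(C)(C)C | intermediate |
| 3 | 1-(triphenylphosphoranylidene)propan-2-one | CC(=O)C=P(c1ccccc1)(c1ccccc1)c1ccccc1 | starting material |
| 4 | (E)-4-[2,4-bis(TBSO)phenyl]but-3-en-2-one | CC(=O)/C=C/c1ccc(O[Si](C)(C)C(C)(C)C)cc1O[Si](C)(C)C(C)(C)C | intermediate |
| 5 | 2',4'-dihydroxyacetophenone | CC(=O)c1ccc(O)cc1O | starting material |
| 6 | 2',4'-bis(TBSO)acetophenone | CC(=O)c1ccc(O[Si](C)(C)C(C)(C)C)cc1O[Si](C)(C)C(C)(C)C | intermediate |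
| 7 | 3-[2,4-bis(TBSO)phenyl]-3-oxopropanoic acid | OC(=O)CC(=O)c1ccc(O[Si](C)(C)C(C)(C)C)cc1O[Si](C)(C)C(C)(C)C | intermediate |
| 8 | (S)-1,3-bis[2,4-bis(TBSO)phenyl]hexane-1,5-dione | O=C(c1ccc(O[Si](C)(C)C(C)(C)C)cc1O[Si](C)(C)C(C)(C)C)C[C@@H](c1ccc(O[Si](C)(C)C(C)(C)C)cc1O[Si](C)(C)C(C)(C)C)CC(C)=O | intermediate |
| 9 | 5-bromo-2,4-dihydroxybenzaldehyde | O=Cc1cc(Br)c(O)cc1O | starting material |
| 10 | 5-bromo-2,4-bis(TBSO)benzaldehyde | O=Cc1cc(Br)c(O[Si](C)(C)C(C)(C)C)cc1O[Si](C)(C)C(C)(C)C | intermediate |
| 11 | (E)-1-bromo-5-(2-iodovinyl)-2,4-bis(TBSO)benzene | I/C=C/c1cc(Br)c(O[Si](C)(C)C(C)(C)C)cc1O[Si](C)(C)C(C)(C)C | intermediate |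
| 12 | (3S,6E)-tertiary styryl carbinol (carbinol epimers) | O=C(c1ccc(O[Si](C)(C)C(C)(C)C)cc1O[Si](C)(C)C(C)(C)C)C[C@@H](c1ccc(O[Si](C)(C)C(C)(C)C)cc1O[Si](C)(C)C(C)(C)C)CC(C)(O)/C=C/c1cc(Br)c(O[Si](C)(C)C(C)(C)C)cc1O[Si](C)(C)C(C)(C)C | intermediate |
| 13 | all-trans (3R,4R,5S) cyclohexene aryl bromide | CC1=C[C@@H](c2cc(Br)c(O[Si](C)(C)C(C)(C)C)cc2O[Si](C)(C)C(C)(C)C)[C@H](C(=O)c2ccc(O[Si](C)(C)C(C)(C)C)cc2O[Si](C)(C)C(C)(C)C)[C@@H](c2ccc(O[Si](C)(C)C(C)(C)C)cc2O[Si](C)(C)C(C)(C)C)C1 | intermediate |
| 14 | corresponding aryl pinacol boronate | CC1=C[C@@H](c2cc(B3OC(C)(C)C(C)(C)O3)c(O[Si](C)(C)C(C)(C)C)cc2O[Si](C)(C)C(C)(C)C)[C@H](C(=O)c2ccc(O[Si](C)(C)C(C)(C)C)cc2O[Si](C)(C)C(C)(C)C)[C@@H](c2ccc(O[Si](C)(C)C(C)(C)C)cc2O[Si](C)(C)C(C)(C)C)C1 | intermediate |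
| 15 | 7-hydroxy-4H-chromen-4-one | O=c1ccoc2cc(O)ccc12 | starting material |
| 16 | 7-(TBSO)-4H-chromen-4-one | O=c1ccoc2cc(O[Si](C)(C)C(C)(C)C)ccc12 | intermediate |
| 17 | hepta-O-TBS guangsangon N | CC1=C[C@@H](c2cc([C@@H]3CC(=O)c4ccc(O[Si](C)(C)C(C)(C)C)cc4O3)c(O[Si](C)(C)C(C)(C)C)cc2O[Si](C)(C)C(C)(C)C)[C@H](C(=O)c2ccc(O[Si](C)(C)C(C)(C)C)cc2O[Si](C)(C)C(C)(C)C)[C@@H](c2ccc(O[Si](C)(C)C(C)(C)C)cc2O[Si](C)(C)C(C)(C)C)C1 | intermediate |
| 18 | guangsangon N | CC1=C[C@@H](c2cc([C@@H]3CC(=O)c4ccc(O)cc4O3)c(O)cc2O)[C@H](C(=O)c2ccc(O)cc2O)[C@@H](c2ccc(O)cc2O)C1 | target |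

## Step count
- Total steps: 13
- Longest linear sequence: 8 (steps 1, 2, 5, 8, 9, 10, 12, 13; the branch through steps 3 and 4 is the same length)

## Steps most likely to fail
1. **Step 9 (cation–enol cyclisation).**
   - Risks: desilylation of the cation to quinone methides or 2H-chromenes, stalling at the dihydropyran, oligomerisation, and alkene migration.
   - Fallback: replace the cationic closure with a neutral metal-allyl closure using a stabilised nucleophile.
     - Run step 5 with allyl 3-aryl-3-oxopropanoate and keep the ester.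
     - Trap the tertiary alkoxide of step 8 as its methyl carbonate.
     - Close C3–C4 by intramolecular Pd(0) Tsuji–Trost alkylation.
     - Remove the ester by Pd/formate deallylative decarboxylation, with C4 again set thermodynamically.
2. **Step 12 (Rh 1,4-addition).**
   - Risks: the boronate is the limiting partner and is hindered by the ortho-OTBS group, so protodeboronation may outcompete insertion.
   - Fallback: build the pyranone ring on the core instead of adding to it.
     - Heck-couple bromide 13 with 1-[2-hydroxy-4-(TBSO)phenyl]prop-2-en-1-one to give the 2'-hydroxychalcone.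
     - Close the ring by a bifunctional cinchona-thiourea oxa-Michael cyclisation.
     - The C2 epimers are diastereomers here and can be separated.
3. **Step 5 (decarboxylative Michael).**
   - Risks: the donor-rich, ortho-substituted enone is a poor iminium acceptor, 7 can simply decarboxylate, and the amine catalyst can aldolise 8.
   - Fallback: set C5 by forming the C5–aryl bond instead. Use Rh/(BINAP-type) asymmetric 1,4-addition of 2,4-bis(TBSO)phenylboronic acid to (E)-1-[2,4-bis(TBSO)phenyl]hex-2-ene-1,5-dione 5-ethylene ketal, then mild ketal hydrolysis to 8.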